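**Retrosynthetic overview**
1. Target ⇐ neopentyl alcohol (final oxidation) ⇐ 12-membered ring closed last by intramolecular B-alkyl Suzuki coupling of a ring vinyl group with a (Z)-2-iodoalkene; this sets the second Z-olefin, and the first comes intact from neryl acetate.
2. Spiro-epoxide ⇐ cyclohexanone (sulfur ylide); its α-side chain ⇐ Michael addition of a regiodefined enolate; quaternary carbon ⇐ anti-selective copper-catalysed addition of the homoprenyl Grignard reagent to a 4-alkyl-3-(hydroxymethyl)cyclohex-2-enone.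
3. That enone (one stereocentre, which relays all others) ⇐ key step: Birch dearomatisation of a 3,4-disubstituted anisole to a prochiral cyclohex-3-enone, then amine-catalysed enantioselective shift of the double bond into conjugation.
4. Anisole ⇐ 3-methoxybenzyl alcohol (bromination, aryl–allyl coupling) + a (Z)-allylic bromide made from neryl acetate.
5. Ring order: six-membered ring first (from the benzene ring), oxirane second, macrocycle last.

Assumption: the target is the enantiomer drawn, (1R,3Z,7Z,11R,12S,15S) in bicyclo[9.3.1]pentadecane numbering; in step 6 the pseudoenantiomeric series of the amine catalyst that gives the (4R)-enone is used, and sulfoxides are mixtures at sulfur.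

**Step 1**
Reactants: 1 neryl acetate [(2Z)-3,7-dimethylocta-2,6-dien-1-yl acetate]
Product: 4 (2Z)-6,6-dimethoxy-3-methylhex-2-en-1-ol, via aldehyde acetate 2 (not isolated), via acetal acetate 3 (not isolated)
Conditions: O3 (1.0 equiv), CH2Cl2/MeOH, −78 °C; Me2S; then HC(OMe)3, TsOH (cat.), 20 °C; then K2CO3, 20 °C
Reagents that add atoms: trimethyl orthoformate (COC(OC)OC); methanol (CO)
Why: Ozonolysis is selective for the electron-rich 6,7-olefin (the 2,3-olefin is deactivated by the allylic acetate), and acid-catalysed acetalisation followed by base-catalysed methanolysis of the acetate in the same pot leaves the Z-olefin untouched.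

**Step 2**
Reactants: 4 (2Z)-6,6-dimethoxy-3-methylhex-2-en-1-ol
Product: 6 (2Z)-1-bromo-6,6-dimethoxy-3-methylhex-2-ene, via allylic mesylate 5 (not isolated)
Conditions: MsCl, Et3N, THF, −40 °C; then LiBr, 0 °C
Reagents that add atoms: lithium bromide ([Li+].[Br-])
Why: Mesylation and SN2 displacement by bromide (Finkelstein-type) under non-acidic conditions keep the acetal and the Z geometry.

**Step 3**
Reactants: 7 3-methoxybenzyl alcohol
Product: 8 (2-bromo-5-methoxyphenyl)methanol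
Conditions: NBS, MeCN, 0 → 20 °C
Reagents that add atoms: N-bromosuccinimide (O=C1CCC(=O)N1Br)
Why: Electrophilic aromatic bromination occurs para to the methoxy group.

**Step 4**
Reactants: 8 (2-bromo-5-methoxyphenyl)methanol; 6 (2Z)-1-bromo-6,6-dimethoxy-3-methylhex-2-ene
Product: 10 {2-[(2Z)-6,6-dimethoxy-3-methylhex-2-en-1-yl]-5-methoxyphenyl}methanol, via dilithio species 9 (not isolated)
Conditions: n-BuLi (2.1 equiv), THF, −78 °C; CuBr·SMe2 (10 mol%); then 6, −78 → 0 °C; aq. NH4Cl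
Reagents that add atoms: none
Why: O–H deprotonation plus bromine–lithium exchange gives the aryllithium alkoxide, whose copper-catalysed SN2 allylation takes place at the primary carbon (attack at the other allyl terminus would build a quaternary carbon), so the Z-olefin is retained.

**Step 5**
Reactants: 10 {2-[(2Z)-6,6-dimethoxy-3-methylhex-2-en-1-yl]-5-methoxyphenyl}methanol
Product: 12 4-[(2Z)-6,6-dimethoxy-3-methylhex-2-en-1-yl]-3-(hydroxymethyl)cyclohex-3-en-1-one, via dihydroanisole 11 (not isolated)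
Conditions: Li, NH3(l), THF, t-BuOH, −78 → −33 °C; NH4Cl; then (CO2H)2, MeOH/H2O, 0 °C
Reagents that add atoms: water (O)
Why: Key step, a Birch reduction that leaves all three donor substituents on sp2 carbons (the benzylic C–O bond is protected as its alkoxide, the isolated olefin and the acetal are inert), followed by mild enol-ether hydrolysis that gives the non-conjugated, still achiral enone.

**Step 6**
Reactants: 12 4-[(2Z)-6,6-dimethoxy-3-methylhex-2-en-1-yl]-3-(hydroxymethyl)cyclohex-3-en-1-one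
Product: 13 (4R)-4-[(2Z)-6,6-dimethoxy-3-methylhex-2-en-1-yl]-3-(hydroxymethyl)cyclohex-2-en-1-one
Conditions: 9-amino-9-deoxy-epi-quinidine or 9-amino-9-deoxy-epi-quinine (10 mol%; pseudoenantiomer chosen for the C4 configuration of 13), CF3CO2H (20 mol%), PhMe, −25 °C
Reagents that add atoms: none
Why: Enantioselective β,γ→α,β enone isomerisation by cooperative iminium–base catalysis, in which the chiral primary amine forms a dienamine and its protonated quinuclidine delivers the proton to one face of C4, setting the first stereocentre (4R).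

**Step 7**
Reactants: 13 (4R)-4-[(2Z)-6,6-dimethoxy-3-methylhex-2-en-1-yl]-3-(hydroxymethyl)cyclohex-2-en-1-one; 14 5-bromo-2-methylpent-2-ene
Product: 17 {[(3S,4R)-4-[(2Z)-6,6-dimethoxy-3-methylhex-2-en-1-yl]-3-(4-methylpent-3-en-1-yl)-3-{[(trimethylsilyl)oxy]methyl}cyclohex-1-en-1-yl]oxy}(trimethyl)silane, via Grignard reagent 15 (not isolated), via silyl ether 16 (not isolated)
Conditions: 14, Mg, THF, 20 °C; then 13, CuBr·SMe2 (10 mol%), TMSCl (4 equiv), HMPA, THF, −78 → −40 °C (2.3 equiv of 15)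
Reagents that add atoms: chlorotrimethylsilane (C[Si](C)(C)Cl)
Why: TMSCl-accelerated copper-catalysed conjugate addition in which the first equivalent of 15 deprotonates the alcohol (silylated in situ) and the homoprenyl group then adds to C3 anti to the pseudoaxial C4 side chain, giving the quaternary centre (3S) with CH2O cis to the C4 chain and trapping the enolate as the regiodefined silyl enol ether.

**Step 8**
Reactants: 17 bis-silyl compound from step 7; 18 phenyl vinyl sulfoxide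
Product: 21 (2R,3S,4R)-3-(hydroxymethyl)-4-[(2Z)-3-methyl-6-oxohex-2-en-1-yl]-3-(4-methylpent-3-en-1-yl)-2-[2-(phenylsulfinyl)ethyl]cyclohexan-1-one, via lithium enolate 19 (not isolated), via silylated acetal adduct 20 (not isolated)
Conditions: MeLi, THF, 0 °C; then 18, −78 → −30 °C; then 1 M HCl, THF, 20 °C
Reagents that add atoms: water (O)
Why: MeLi unmasks the regiodefined lithium enolate, which undergoes Michael addition to the vinyl sulfoxide (a vinyl cation equivalent) by axial attack on the half-chair that keeps the C4 chain equatorial, that is anti to the axial CH2OSiMe3 group and free of a 1,3-diaxial clash, giving the 2,4-trans ketone (2R); the HCl work-up cleaves the silyl ether and the acetal.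

**Step 9**
Reactants: 21 keto aldehyde from step 8
Product: 22 (2R,3S,4R)-3-(hydroxymethyl)-4-[(2Z,6Z)-7-iodo-3-methylocta-2,6-dien-1-yl]-3-(4-methylpent-3-en-1-yl)-2-[2-(phenylsulfinyl)ethyl]cyclohexan-1-one
Conditions: Ph3PEtI, n-BuLi, THF, 20 °C; I2, −78 °C; NaN(SiMe3)2, −20 °C; then 21, −78 → −20 °C (ylide 2.5 equiv)
Reagents that add atoms: ethyltriphenylphosphonium iodide (CC[P+](c1ccccc1)(c1ccccc1)c1ccccc1.[I-]); iodine (II)
Why: Wittig olefination with the α-iodo ylide (Stork–Zhao type) converts the aldehyde, much faster than the hindered ketone, into the (Z)-2-iodoalkene under kinetic control; the free alcohol only consumes excess ylide.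

**Step 10**
Reactants: 22 vinyl iodide ketone from step 9
Product: 23 [(3S,4R,5S,6R)-6-[(2Z,6Z)-7-iodo-3-methylocta-2,6-dien-1-yl]-5-(4-methylpent-3-en-1-yl)-4-[2-(phenylsulfinyl)ethyl]-1-oxaspiro[2.5]octan-5-yl]methanol
Conditions: Me3SI, KN(SiMe3)2, THF, −10 °C; then 22, −10 → 20 °C (ylide 3 equiv)
Reagents that add atoms: trimethylsulfonium iodide (C[S+](C)C.[I-])
Why: Corey–Chaykovsky epoxidation, in which the sulfonium ylide transfers CH2 irreversibly to the ketone face opposite the adjacent sulfinylethyl chain and the homoprenyl group (both on the other face), giving the (3S) spiro-epoxide with oxygen cis to these two groups and fixing the former α-stereocentre against epimerisation.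

**Step 11**
Reactants: 23 epoxy sulfoxide from step 10
Product: 24 [(3S,4R,5S,6R)-4-ethenyl-6-[(2Z,6Z)-7-iodo-3-methylocta-2,6-dien-1-yl]-5-(4-methylpent-3-en-1-yl)-1-oxaspiro[2.5]octan-5-yl]methanol
Conditions: CaCO3, PhMe, 110 °C
Reagents that add atoms: none
Why: Thermal syn-elimination of the sulfoxide can only take the β-hydrogen of the CH2 next to the ring and so unveils the vinyl group under neutral conditions that spare the epoxide and the vinyl iodide.

**Step 12**
Reactants: 24 vinyl epoxide from step 11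
Product: 26 [(1R,3Z,7Z,11R,12S,15S)-4,8-dimethyl-15-(4-methylpent-3-en-1-yl)spiro[bicyclo[9.3.1]pentadeca-3,7-diene-12,2'-oxiran]-15-yl]methanol, via bis-boryl intermediate 25 (not isolated)
Conditions: 9-BBN-H (2.5 equiv), THF, 0 → 20 °C; then slow addition to PdCl2(dppf) (10 mol%), AsPh3, Cs2CO3, DMF/THF/H2O, 50 °C, 2 mM
Reagents that add atoms: none
Why: 9-BBN-H hydroborates only the monosubstituted alkene (anti-Markovnikov), and the primary alkylborane closes the 12-membered ring by intramolecular B-alkyl Suzuki–Miyaura coupling with retention of the Z vinyl iodide geometry, without forming a new stereocentre.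

**Step 13**
Reactants: 26 macrocyclic epoxy alcohol from step 12
Product: 27 (1R,3Z,7Z,11R,12S,15S)-4,8-dimethyl-15-(4-methylpent-3-en-1-yl)spiro[bicyclo[9.3.1]pentadeca-3,7-diene-12,2'-oxirane]-15-carbaldehyde (CNP0283574.1)
Conditions: Dess–Martin periodinane, NaHCO3, CH2Cl2, 0 → 20 °C
Reagents that add atoms: none
Why: Buffered Dess–Martin oxidation turns the neopentyl primary alcohol into the aldehyde without touching the epoxide or the three trisubstituted olefins.

**Compound list**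
1 | neryl acetate, (2Z)-3,7-dimethylocta-2,6-dien-1-yl acetate | CC(C)=CCC/C(C)=C\COC(C)=O | starting material
2 | (4Z)-6-acetoxy-4-methylhex-4-enal | O=CCC/C(C)=C\COC(C)=O | intermediate
3 | (2Z)-6,6-dimethoxy-3-methylhex-2-en-1-yl acetate | COC(OC)CC/C(C)=C\COC(C)=O | intermediate
4 | (2Z)-6,6-dimethoxy-3-methylhex-2-en-1-ol | COC(OC)CC/C(C)=C\CO | intermediate
5 | (2Z)-6,6-dimethoxy-3-methylhex-2-en-1-yl methanesulfonate | COC(OC)CC/C(C)=C\COS(C)(=O)=O | intermediate
6 | (2Z)-1-bromo-6,6-dimethoxy-3-methylhex-2-ene | COC(OC)CC/C(C)=C\CBr | intermediate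
7 | 3-methoxybenzyl alcohol | COc1cccc(CO)c1 | starting material
8 | (2-bromo-5-methoxyphenyl)methanol | COc1ccc(Br)c(CO)c1 | intermediate
9 | lithium (2-lithio-5-methoxyphenyl)methanolate | [Li]OCc1cc(OC)ccc1[Li] | intermediate
10 | {2-[(2Z)-6,6-dimethoxy-3-methylhex-2-en-1-yl]-5-methoxyphenyl}methanol | COc1ccc(C/C=C(C)\CCC(OC)OC)c(CO)c1 | intermediate
11 | {2-[(2Z)-6,6-dimethoxy-3-methylhex-2-en-1-yl]-5-methoxycyclohexa-1,4-dien-1-yl}methanol | COC1=CCC(C/C=C(C)\CCC(OC)OC)=C(CO)C1 | intermediate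
12 | 4-[(2Z)-6,6-dimethoxy-3-methylhex-2-en-1-yl]-3-(hydroxymethyl)cyclohex-3-en-1-one | O=C1CCC(C/C=C(C)\CCC(OC)OC)=C(CO)C1 | intermediate
13 | (4R)-4-[(2Z)-6,6-dimethoxy-3-methylhex-2-en-1-yl]-3-(hydroxymethyl)cyclohex-2-en-1-one | O=C1C=C(CO)[C@@H](C/C=C(C)\CCC(OC)OC)CC1 | intermediate
14 | 5-bromo-2-methylpent-2-ene | CC(C)=CCCBr | starting material
15 | (4-methylpent-3-en-1-yl)magnesium bromide | CC(C)=CCC[Mg]Br | intermediate
16 | (4R)-4-[(2Z)-6,6-dimethoxy-3-methylhex-2-en-1-yl]-3-{[(trimethylsilyl)oxy]methyl}cyclohex-2-en-1-one | O=C1C=C(CO[Si](C)(C)C)[C@@H](C/C=C(C)\CCC(OC)OC)CC1 | intermediate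
17 | {[(3S,4R)-4-[(2Z)-6,6-dimethoxy-3-methylhex-2-en-1-yl]-3-(4-methylpent-3-en-1-yl)-3-{[(trimethylsilyl)oxy]methyl}cyclohex-1-en-1-yl]oxy}(trimethyl)silane | C[Si](C)(C)OC1=C[C@](CO[Si](C)(C)C)(CCC=C(C)C)[C@@H](C/C=C(C)\CCC(OC)OC)CC1 | intermediate
18 | phenyl vinyl sulfoxide | C=CS(=O)c1ccccc1 | starting material
19 | lithium (3S,4R)-4-[(2Z)-6,6-dimethoxy-3-methylhex-2-en-1-yl]-3-(4-methylpent-3-en-1-yl)-3-{[(trimethylsilyl)oxy]methyl}cyclohex-1-en-1-olate | [Li]OC1=C[C@](CO[Si](C)(C)C)(CCC=C(C)C)[C@@H](C/C=C(C)\CCC(OC)OC)CC1 | intermediate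
20 | (2R,3S,4R)-4-[(2Z)-6,6-dimethoxy-3-methylhex-2-en-1-yl]-3-(4-methylpent-3-en-1-yl)-2-[2-(phenylsulfinyl)ethyl]-3-{[(trimethylsilyl)oxy]methyl}cyclohexan-1-one | O=C1CC[C@H](C/C=C(C)\CCC(OC)OC)[C@@](CO[Si](C)(C)C)(CCC=C(C)C)[C@H]1CCS(=O)c1ccccc1 | intermediate
21 | (2R,3S,4R)-3-(hydroxymethyl)-4-[(2Z)-3-methyl-6-oxohex-2-en-1-yl]-3-(4-methylpent-3-en-1-yl)-2-[2-(phenylsulfinyl)ethyl]cyclohexan-1-one | O=C1CC[C@H](C/C=C(C)\CCC=O)[C@@](CO)(CCC=C(C)C)[C@H]1CCS(=O)c1ccccc1 | intermediate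
22 | (2R,3S,4R)-3-(hydroxymethyl)-4-[(2Z,6Z)-7-iodo-3-methylocta-2,6-dien-1-yl]-3-(4-methylpent-3-en-1-yl)-2-[2-(phenylsulfinyl)ethyl]cyclohexan-1-one | O=C1CC[C@H](C/C=C(C)\CC/C=C(/C)I)[C@@](CO)(CCC=C(C)C)[C@H]1CCS(=O)c1ccccc1 | intermediate
23 | [(3S,4R,5S,6R)-6-[(2Z,6Z)-7-iodo-3-methylocta-2,6-dien-1-yl]-5-(4-methylpent-3-en-1-yl)-4-[2-(phenylsulfinyl)ethyl]-1-oxaspiro[2.5]octan-5-yl]methanol | C1O[C@]12CC[C@H](C/C=C(C)\CC/C=C(/C)I)[C@@](CO)(CCC=C(C)C)[C@H]2CCS(=O)c1ccccc1 | intermediate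
24 | [(3S,4R,5S,6R)-4-ethenyl-6-[(2Z,6Z)-7-iodo-3-methylocta-2,6-dien-1-yl]-5-(4-methylpent-3-en-1-yl)-1-oxaspiro[2.5]octan-5-yl]methanol | C1O[C@]12CC[C@H](C/C=C(C)\CC/C=C(/C)I)[C@@](CO)(CCC=C(C)C)[C@H]2C=C | intermediate
25 | compound 24 with the vinyl group converted into CH2CH2–B(9-borabicyclo[3.3.1]nonan-9-yl) and the CH2OH group into its 9-BBN borinate | C1O[C@]12CC[C@H](C/C=C(C)\CC/C=C(/C)I)[C@@](COB3C4CCCC3CCC4)(CCC=C(C)C)[C@H]2CCB1C2CCCC1CCC2 | intermediate
26 | [(1R,3Z,7Z,11R,12S,15S)-4,8-dimethyl-15-(4-methylpent-3-en-1-yl)spiro[bicyclo[9.3.1]pentadeca-3,7-diene-12,2'-oxiran]-15-yl]methanol | CC(C)=CCC[C@]1(CO)[C@H]2C/C=C(/C)CC/C=C(/C)CC[C@H]1[C@@]1(CC2)CO1 | intermediate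
27 | (1R,3Z,7Z,11R,12S,15S)-4,8-dimethyl-15-(4-methylpent-3-en-1-yl)spiro[bicyclo[9.3.1]pentadeca-3,7-diene-12,2'-oxirane]-15-carbaldehyde | CC(C)=CCC[C@]1(C=O)[C@H]2C/C=C(/C)CC/C=C(/C)CC[C@H]1[C@@]1(CC2)CO1 | target

**Step count and risks**
Total: 13 steps. Longest linear sequence: 12 steps (from 1 through steps 1, 2 and 4–13).

Step 6 is the first of the three steps most likely to fail, because the 3-hydroxymethyl-4-alkyl substitution may give low enantioselectivity in the amine-catalysed isomerisation. The fallback sets out from 12: DBU in CH2Cl2 conjugates it to racemic 4-[(2Z)-6,6-dimethoxy-3-methylhex-2-en-1-yl]-3-(hydroxymethyl)cyclohex-2-en-1-one F1, which is separated by preparative chromatography on an amylose-type chiral stationary phase. The unwanted (4S)-4-[(2Z)-6,6-dimethoxy-3-methylhex-2-en-1-yl]-3-(hydroxymethyl)cyclohex-2-en-1-one F2 is returned to 12 by kinetic deconjugation (KOt-Bu, THF, −78 °C; AcOH) and recycled. The route is rejoined at 13.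

Step 8 is the second, because Michael addition of a hindered ketone enolate to phenyl vinyl sulfoxide may be slow or give double addition. The fallback sets out from 17: enolate 19 is regenerated with MeLi and trapped in an aldol reaction with (phenylselanyl)acetaldehyde to give the ring-C2 1-hydroxy-2-(phenylselanyl)ethyl ketone F3 (ring configuration as in 20). MsCl/Et3N with cyclohexene as selenium scavenger eliminates it to (2R,3S,4R)-4-[(2Z)-6,6-dimethoxy-3-methylhex-2-en-1-yl]-2-ethenyl-3-(4-methylpent-3-en-1-yl)-3-{[(trimethylsilyl)oxy]methyl}cyclohexan-1-one F4. Brief 1 M HCl/THF gives (2R,3S,4R)-2-ethenyl-3-(hydroxymethyl)-4-[(2Z)-3-methyl-6-oxohex-2-en-1-yl]-3-(4-methylpent-3-en-1-yl)cyclohexan-1-one F5, and the iodo-ylide olefination of step 9 gives (2R,3S,4R)-2-ethenyl-3-(hydroxymethyl)-4-[(2Z,6Z)-7-iodo-3-methylocta-2,6-dien-1-yl]-3-(4-methylpent-3-en-1-yl)cyclohexan-1-one F6. Me3SI/KN(SiMe3)2 at −20 °C then forms the epoxide and rejoins the route at 24.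

Step 12 is the third, because closing a 12-membered ring that bridges the cyclohexane in a trans-1,3 fashion by B-alkyl Suzuki coupling may lose to oligomerisation or protodeboronation. The fallback sets out from 24: hydroboration with 9-BBN-H and oxidation with NaBO3·4H2O give [(3S,4R,5S,6R)-4-(2-hydroxyethyl)-6-[(2Z,6Z)-7-iodo-3-methylocta-2,6-dien-1-yl]-5-(4-methylpent-3-en-1-yl)-1-oxaspiro[2.5]octan-5-yl]methanol F7. I2/PPh3/imidazole at 0 °C converts only the unhindered primary alcohol into [(3S,4R,5S,6R)-4-(2-iodoethyl)-6-[(2Z,6Z)-7-iodo-3-methylocta-2,6-dien-1-yl]-5-(4-methylpent-3-en-1-yl)-1-oxaspiro[2.5]octan-5-yl]methanol F8. The ring is then closed by nickel-catalysed reductive cross-electrophile coupling of the alkyl iodide with the vinyl iodide (NiBr2(dme), 4,4'-di-tert-butyl-2,2'-bipyridine, Mn, DMA, high dilution), which rejoins the route at 26.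

**Further compounds**
F1 | step 6 | racemic 4-[(2Z)-6,6-dimethoxy-3-methylhex-2-en-1-yl]-3-(hydroxymethyl)cyclohex-2-en-1-one | O=C1C=C(CO)C(C/C=C(C)\CCC(OC)OC)CC1
F2 | step 6 | (4S)-4-[(2Z)-6,6-dimethoxy-3-methylhex-2-en-1-yl]-3-(hydroxymethyl)cyclohex-2-en-1-one | O=C1C=C(CO)[C@H](C/C=C(C)\CCC(OC)OC)CC1
F3 | step 8 | ring-C2 1-hydroxy-2-(phenylselanyl)ethyl ketone (aldol adduct of 19, ring configuration as in 20, carbinol centre unassigned) | O=C1CC[C@H](C/C=C(C)\CCC(OC)OC)[C@@](CO[Si](C)(C)C)(CCC=C(C)C)[C@H]1C(O)C[Se]c1ccccc1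
F4 | step 8 | (2R,3S,4R)-4-[(2Z)-6,6-dimethoxy-3-methylhex-2-en-1-yl]-2-ethenyl-3-(4-methylpent-3-en-1-yl)-3-{[(trimethylsilyl)oxy]methyl}cyclohexan-1-one | O=C1CC[C@H](C/C=C(C)\CCC(OC)OC)[C@@](CO[Si](C)(C)C)(CCC=C(C)C)[C@H]1C=C
F5 | step 8 | (2R,3S,4R)-2-ethenyl-3-(hydroxymethyl)-4-[(2Z)-3-methyl-6-oxohex-2-en-1-yl]-3-(4-methylpent-3-en-1-yl)cyclohexan-1-one | O=C1CC[C@H](C/C=C(C)\CCC=O)[C@@](CO)(CCC=C(C)C)[C@H]1C=C
F6 | step 8 | (2R,3S,4R)-2-ethenyl-3-(hydroxymethyl)-4-[(2Z,6Z)-7-iodo-3-methylocta-2,6-dien-1-yl]-3-(4-methylpent-3-en-1-yl)cyclohexan-1-one | O=C1CC[C@H](C/C=C(C)\CC/C=C(/C)I)[C@@](CO)(CCC=C(C)C)[C@H]1C=C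
F7 | step 12 | [(3S,4R,5S,6R)-4-(2-hydroxyethyl)-6-[(2Z,6Z)-7-iodo-3-methylocta-2,6-dien-1-yl]-5-(4-methylpent-3-en-1-yl)-1-oxaspiro[2.5]octan-5-yl]methanol | C1O[C@]12CC[C@H](C/C=C(C)\CC/C=C(/C)I)[C@@](CO)(CCC=C(C)C)[C@H]2CCO
F8 | step 12 | [(3S,4R,5S,6R)-4-(2-iodoethyl)-6-[(2Z,6Z)-7-iodo-3-methylocta-2,6-dien-1-yl]-5-(4-methylpent-3-en-1-yl)-1-oxaspiro[2.5]octan-5-yl]methanol | C1O[C@]12CC[C@H](C/C=C(C)\CC/C=C(/C)I)[C@@](CO)(CCC=C(C)C)[C@H]2CCI
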